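The α-methylene-γ-butyrolactone (C11=C13, C12, ring O, C8, C7; germacrane numbering) shares its C7–C8 bond with the ten-membered carbocycle, so both rings are closed together from an open chain. The precursor is an acyclic (E,Z)-diene aldehyde: C8 is the aldehyde, and a terminal allene (C13=C11=C7) next to the silylated C6 carbinol serves as a latent 2-carboxyallyl unit; the C15 ester is already in place. Zerovalent nickel joins CO2 to the central allene carbon, the resulting allylnickel carboxylate adds through C7 to the aldehyde, closing the carbocycle and setting C7 and C8, and the γ-hydroxy acid lactonises. The chain comes from carboalumination, Horner–Wadsworth–Emmons olefination, asymmetric alkynylation and SN2′ hydride delivery.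

Key step: step 16

Remark on numbering: C1=C10 carries the C14 methyl, C4=C5 the C15 acyloxymethyl group, C6 is the carbinol, C7/C8 the ring fusion, C11=C13 the methylene unit and C12 the lactone carbonyl.
Assumption: the (S,S)-ProPhenol–zinc catalyst is taken to give the (4R)-alcohol 13 in step 6; if the sense is the opposite on this enal, the (R,R)-ligand is used.

**Route**

Step 1
Reactants: 1 tert-butyl(but-3-yn-1-yloxy)dimethylsilane; 2 oxirane
Product: 5 (3E)-6-{[tert-butyl(dimethyl)silyl]oxy}-4-methylhex-3-en-1-ol, via alkenylalane 3 (not isolated), via lithium alanate 4 (not isolated)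
Conditions: AlMe3, (C5H5)2ZrCl2 (20 mol%), CH2Cl2, 0 °C to rt; n-BuLi, THF, −78 °C; then 2, −78 to 0 °C; aq. Rochelle salt
Reagents that add atoms: trimethylaluminium, C[Al](C)C
Why: Negishi zirconium-catalysed carboalumination adds methyl and aluminium syn across the terminal alkyne with methyl on the internal carbon, and the derived alanate opens oxirane with retention at the alkenyl carbon, which fixes the E geometry of the future C1=C10 bond.

Step 2
Reactants: 5 (3E)-6-{[tert-butyl(dimethyl)silyl]oxy}-4-methylhex-3-en-1-ol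
Product: 6 tert-butyl{[(3E)-6-iodo-3-methylhex-3-en-1-yl]oxy}dimethylsilane
Conditions: I2, PPh3, imidazole, CH2Cl2, 0 °C
Reagents that add atoms: iodine, II
Why: Appel-type iodination converts the primary alcohol into the iodide by SN2 displacement of the oxyphosphonium group without touching the silyl ether or the alkene.

Step 3
Reactants: 6 tert-butyl{[(3E)-6-iodo-3-methylhex-3-en-1-yl]oxy}dimethylsilane; 7 triethyl phosphonoacetate
Product: 8 ethyl (5E)-8-{[tert-butyl(dimethyl)silyl]oxy}-2-(diethoxyphosphoryl)-6-methyloct-5-enoate (racemic at C2)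
Conditions: NaH, DMF, 0 °C; then 6, 60 °C
Reagents that add atoms: none
Why: SN2 alkylation of the sodium salt of the phosphonoacetate with the unhindered primary iodide installs C4 together with the phosphonate needed for the next olefination.

Step 4
Reactants: 8 ethyl (5E)-8-{[tert-butyl(dimethyl)silyl]oxy}-2-(diethoxyphosphoryl)-6-methyloct-5-enoate; 9 2,2-dimethoxyacetaldehyde
Product: 10 ethyl (2E)-2-[(3E)-6-{[tert-butyl(dimethyl)silyl]oxy}-4-methylhex-3-en-1-yl]-4,4-dimethoxybut-2-enoate
Conditions: NaH, THF, 0 °C; 9 (dry toluene solution), 0 °C to rt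
Reagents that add atoms: none
Why: Horner–Wadsworth–Emmons olefination of an α-alkylated phosphonoacetate places the ester trans to the aldehyde-derived carbon, which is exactly the C3/C6-cis relationship that the ring-cis C4=C5 bond of the target needs.

Step 5
Reactants: 10 ethyl (2E)-2-[(3E)-6-{[tert-butyl(dimethyl)silyl]oxy}-4-methylhex-3-en-1-yl]-4,4-dimethoxybut-2-enoate
Product: 11 ethyl (2E)-2-[(3E)-6-{[tert-butyl(dimethyl)silyl]oxy}-4-methylhex-3-en-1-yl]-4-oxobut-2-enoate
Conditions: In(OTf)3 (2 mol%), acetone/H2O, rt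
Reagents that add atoms: water, O
Why: Lewis-acid-catalysed acetal hydrolysis frees the aldehyde under conditions that spare the primary silyl ether, and the ester-trans-to-formyl (fumarate-like) geometry is the thermodynamically preferred one, so the olefin geometry cannot erode.

Step 6
Reactants: 11 ethyl (2E)-2-[(3E)-6-{[tert-butyl(dimethyl)silyl]oxy}-4-methylhex-3-en-1-yl]-4-oxobut-2-enoate; 12 2-(prop-2-yn-1-yloxy)oxane
Product: 13 ethyl (2E,4R)-2-[(3E)-6-{[tert-butyl(dimethyl)silyl]oxy}-4-methylhex-3-en-1-yl]-4-hydroxy-7-(oxan-2-yloxy)hept-2-en-5-ynoate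
Conditions: (S,S)-ProPhenol (20 mol%), ZnMe2 (3 equiv), Ph3P=O (40 mol%), toluene, 0 °C; aq. NH4Cl
Reagents that add atoms: none
Why: Dinuclear zinc–ProPhenol-catalysed enantioselective addition of the alkynylzinc to the aldehyde (catalytic asymmetric alkynylation) creates the C6 carbinol with reagent control, 1,2-addition being the normal mode of alkynylzinc species even on an enal.

Step 7
Reactants: 13 ethyl (2E,4R)-2-[(3E)-6-{[tert-butyl(dimethyl)silyl]oxy}-4-methylhex-3-en-1-yl]-4-hydroxy-7-(oxan-2-yloxy)hept-2-en-5-ynoate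
Product: 14 (2E,4S)-2-[(3E)-6-{[tert-butyl(dimethyl)silyl]oxy}-4-methylhex-3-en-1-yl]hepta-2,5,6-triene-1,4-diol
Conditions: LiAlH4 (excess), Et2O, 0 °C to gentle reflux; Fieser work-up
Reagents that add atoms: none
Why: LiAlH4 reduces the ester to the C15 allylic alcohol and, by alkoxide-directed trans-hydroalumination of the propargylic alcohol with hydride delivery to the carbon next to the carbinol, expels the tetrahydropyranyloxy group in an anti SN2′ elimination to give the terminal allene without touching the C6 stereocentre (the descriptor changes from R to S only through the priority rules).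

Step 8
Reactants: 15 (2E)-but-2-enal
Product: 16 (2Z)-2-iodobut-2-enal
Conditions: I2, K2CO3, DMAP (20 mol%), THF/H2O, rt
Reagents that add atoms: iodine, II
Why: Amine-catalysed α-iodination of the enal (conjugate addition of DMAP, iodination of the enolate, elimination) gives the 2-iodoenal with the methyl group kept trans to the formyl group, that is the Z-iodide.

Step 9
Reactants: 16 (2Z)-2-iodobut-2-enal
Product: 17 (2Z)-2-iodobut-2-en-1-ol
Conditions: NaBH4, MeOH, 0 °C
Reagents that add atoms: none
Why: Borohydride 1,2-reduction of the aldehyde gives the allylic alcohol with the alkenyl iodide geometry intact.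

Step 10
Reactants: 17 (2Z)-2-iodobut-2-en-1-ol
Product: 18 tert-butyl{[(2Z)-2-iodobut-2-en-1-yl]oxy}diphenylsilane
Conditions: TBDPSCl, imidazole, CH2Cl2, rt
Reagents that add atoms: tert-butyl(chloro)diphenylsilane, CC(C)(C)[Si](Cl)(c1ccccc1)c1ccccc1
Why: Standard silylation of the primary alcohol protects it for the carbonylation and the later esterification.

Step 11
Reactants: 18 tert-butyl{[(2Z)-2-iodobut-2-en-1-yl]oxy}diphenylsilane
Product: 19 (2Z)-2-({[tert-butyl(diphenyl)silyl]oxy}methyl)but-2-enoic acid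
Conditions: Pd(OAc)2 (5 mol%), PPh3, CO (1 atm), K2CO3, DMF/H2O, 60 °C; then 1 M HCl
Reagents that add atoms: carbon monoxide, [C-]#[O+]; water, O
Why: Palladium-catalysed hydroxycarbonylation of the alkenyl iodide (oxidative addition, CO insertion, hydrolysis of the acylpalladium) replaces iodine by CO2H with retention, which gives the methyl-cis-to-carboxyl (Z) acid.

Step 12
Reactants: 14 (2E,4S)-2-[(3E)-6-{[tert-butyl(dimethyl)silyl]oxy}-4-methylhex-3-en-1-yl]hepta-2,5,6-triene-1,4-diol; 19 (2Z)-2-({[tert-butyl(diphenyl)silyl]oxy}methyl)but-2-enoic acid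
Product: 20 (2E,4S)-2-[(3E)-6-{[tert-butyl(dimethyl)silyl]oxy}-4-methylhex-3-en-1-yl]-4-hydroxyhepta-2,5,6-trien-1-yl (2Z)-2-({[tert-butyl(diphenyl)silyl]oxy}methyl)but-2-enoate
Conditions: PPh3, DIAD (1.05 equiv each), THF, 0 °C
Reagents that add atoms: none
Why: Mitsunobu esterification activates the unhindered primary allylic hydroxyl, which the carboxylate displaces (SN2), so the acid carbonyl is never activated and the Z geometry of the acid survives, while the hindered secondary C6 hydroxyl remains free.

Step 13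
Reactants: 20 (the C15 ester with free C6 hydroxyl)
Product: 21 (2E,4S)-4-{[tert-butyl(dimethyl)silyl]oxy}-2-[(3E)-6-{[tert-butyl(dimethyl)silyl]oxy}-4-methylhex-3-en-1-yl]hepta-2,5,6-trien-1-yl (2Z)-2-({[tert-butyl(diphenyl)silyl]oxy}methyl)but-2-enoate
Conditions: TBSOTf, 2,6-lutidine, CH2Cl2, −78 °C
Reagents that add atoms: tert-butyldimethylsilyl trifluoromethanesulfonate, CC(C)(C)[Si](C)(C)OS(=O)(=O)C(F)(F)F
Why: Silylation of the secondary α-allenic alcohol with the silyl triflate protects C6–OH against alkoxide chemistry (protonolysis of the allylnickel, lactone migration) in the key step.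

Step 14
Reactants: 21 (tris-silyl ether)
Product: 22 (2E,4S)-4-{[tert-butyl(dimethyl)silyl]oxy}-2-[(3E)-6-hydroxy-4-methylhex-3-en-1-yl]hepta-2,5,6-trien-1-yl (2Z)-2-({[tert-butyl(diphenyl)silyl]oxy}methyl)but-2-enoate
Conditions: HF·pyridine, pyridine, THF, 0 °C
Reagents that add atoms: none
Why: Buffered HF·pyridine cleaves the primary TBS ether much faster than the secondary allylic TBS ether or the TBDPS ether (selective desilylation by steric differentiation).

Step 15
Reactants: 22 (C8 primary alcohol)
Product: 23 (2E,4S)-4-{[tert-butyl(dimethyl)silyl]oxy}-2-[(3E)-4-methyl-6-oxohex-3-en-1-yl]hepta-2,5,6-trien-1-yl (2Z)-2-({[tert-butyl(diphenyl)silyl]oxy}methyl)but-2-enoate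
Conditions: Dess–Martin periodinane, NaHCO3, CH2Cl2, 0 °C; used at once without chromatography
Reagents that add atoms: none
Why: Buffered Dess–Martin oxidation gives the β,γ-unsaturated aldehyde under neutral conditions, and immediate use avoids migration of the C1=C10 bond into conjugation.

Step 16
Reactants: 23 (allenyl aldehyde)
Product: 26 6-O-TBS side-chain-O-TBDPS bis(silyl) ether of the target lactone, via oxanickelacycle 24 (not isolated), via hydroxy acid 25 (not isolated)
Conditions: Ni(cod)2 (1.05 equiv), DBU (2.1 equiv), CO2 (1 atm), THF, −20 °C; dilution to 2 mM with CO2-saturated THF, −20 °C to rt; 1 M HCl; PPTS, CH2Cl2, rt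
Reagents that add atoms: carbon dioxide, O=C=O
Why: Proposed new method: zerovalent nickel ligated by DBU couples the terminal allene with CO2 by oxidative cyclisation at the central allene carbon (C11–C12) to give oxanickelacycle 24, an allylnickel carboxylate, whose allyl unit then adds through its substituted terminus C7 to the tethered aldehyde carbon C8 in a six-membered chair transition state (C7–C8), and acidification lactonises the γ-hydroxy acid 25. The closest known reaction type is the nickel-mediated sequential addition of CO2 and an aldehyde to a terminal allene, known between separate partners, combined here with the ring-closing logic of Nozaki–Hiyama-type allylmetal macrocyclisations used for germacranolides. The ten-membered carbocycle closes by intramolecular SE2′ allyl transfer (10-membered ring through a 6-membered metallacyclic transition state) and the lactone by 5-exo-trig acyl substitution of the C8 hydroxyl on the C12 carboxyl group. C7 is controlled by the C6 silyloxy stereocentre, because with H6 eclipsing the allyl plane (allylic 1,3-strain) the tethered aldehyde is expected to reach only the face syn to C5, which corresponds to (6R,7R); C8 follows from the chair with the E-configured σ-allyl (C6 cis to the carboxylate, reached by equilibration through the π-allyl form), which gives the anti adduct, that is the trans-fused lactone (7R,8S). The step needs capture of CO2 at the allene in the presence of the free aldehyde, the allylic ester and two trisubstituted alkenes, and γ- rather than α-attack of the allyl unit: the cumulene is the only strongly binding π-ligand, CO2 is in large excess and ties up DBU as its adduct, the nickelacycle is formed cold with a near-stoichiometric amount of nickel before dilution and warming, and α-attack would require a twelve-membered ring without a cyclic transition state.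

Step 17
Reactants: 26 (bis-silyl ether of the target)
Product: 27 the target, [(3aS,4R,5E,9E,11aS)-4-hydroxy-10-methyl-3-methylidene-2-oxo-2,3,3a,4,7,8,11,11a-octahydrocyclodeca[b]furan-6-yl]methyl (2Z)-2-(hydroxymethyl)but-2-enoate
Conditions: HF·pyridine, pyridine, THF, 0 °C to rt
Reagents that add atoms: none
Why: Fluoride-mediated desilylation with buffered HF·pyridine removes both silyl ethers under mildly acidic conditions that avoid lactone migration to the C6 oxygen, conjugate addition to the α-methylene lactone and isomerisation of the Z-enoate.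

**Compound list**

1 | tert-butyl(but-3-yn-1-yloxy)dimethylsilane | C#CCCO[Si](C)(C)C(C)(C)C | starting material
2 | oxirane | C1CO1 | starting material
3 | [(1E)-4-{[tert-butyl(dimethyl)silyl]oxy}-2-methylbut-1-en-1-yl]dimethylalane | C[Al](C)/C=C(\C)CCO[Si](C)(C)C(C)(C)C | intermediate
4 | lithium butyl[(1E)-4-{[tert-butyl(dimethyl)silyl]oxy}-2-methylbut-1-en-1-yl]dimethylalanate | [Li+].CCCC[Al-](C)(C)/C=C(\C)CCO[Si](C)(C)C(C)(C)C | intermediate
5 | (3E)-6-{[tert-butyl(dimethyl)silyl]oxy}-4-methylhex-3-en-1-ol | CC(C)(C)[Si](C)(C)OCC/C(C)=C/CCO | intermediate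
6 | tert-butyl{[(3E)-6-iodo-3-methylhex-3-en-1-yl]oxy}dimethylsilane | CC(C)(C)[Si](C)(C)OCC/C(C)=C/CCI | intermediate
7 | triethyl phosphonoacetate | CCOC(=O)CP(=O)(OCC)OCC | starting material
8 | ethyl (5E)-8-{[tert-butyl(dimethyl)silyl]oxy}-2-(diethoxyphosphoryl)-6-methyloct-5-enoate (racemic at C2) | CC(C)(C)[Si](C)(C)OCC/C(C)=C/CCC(C(=O)OCC)P(=O)(OCC)OCC | intermediate
9 | 2,2-dimethoxyacetaldehyde | COC(OC)C=O | starting material
10 | ethyl (2E)-2-[(3E)-6-{[tert-butyl(dimethyl)silyl]oxy}-4-methylhex-3-en-1-yl]-4,4-dimethoxybut-2-enoate | CC(C)(C)[Si](C)(C)OCC/C(C)=C/CC/C(C(=O)OCC)=C\C(OC)OC | intermediate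
11 | ethyl (2E)-2-[(3E)-6-{[tert-butyl(dimethyl)silyl]oxy}-4-methylhex-3-en-1-yl]-4-oxobut-2-enoate | CC(C)(C)[Si](C)(C)OCC/C(C)=C/CC/C(C(=O)OCC)=C\C=O | intermediate
12 | 2-(prop-2-yn-1-yloxy)oxane (tetrahydropyranyl propargyl ether) | C#CCOC1CCCCO1 | starting material
13 | ethyl (2E,4R)-2-[(3E)-6-{[tert-butyl(dimethyl)silyl]oxy}-4-methylhex-3-en-1-yl]-4-hydroxy-7-(oxan-2-yloxy)hept-2-en-5-ynoate (both epimers at the oxane acetal carbon) | CC(C)(C)[Si](C)(C)OCC/C(C)=C/CC/C(C(=O)OCC)=C\[C@@H](O)C#CCOC1CCCCO1 | intermediate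
14 | (2E,4S)-2-[(3E)-6-{[tert-butyl(dimethyl)silyl]oxy}-4-methylhex-3-en-1-yl]hepta-2,5,6-triene-1,4-diol | CC(C)(C)[Si](C)(C)OCC/C(C)=C/CC/C(CO)=C\[C@@H](O)C=C=C | intermediate
15 | (2E)-but-2-enal (crotonaldehyde) | C/C=C/C=O | starting material
16 | (2Z)-2-iodobut-2-enal | C/C=C(\I)C=O | intermediate
17 | (2Z)-2-iodobut-2-en-1-ol | C/C=C(\I)CO | intermediate
18 | tert-butyl{[(2Z)-2-iodobut-2-en-1-yl]oxy}diphenylsilane | C/C=C(\I)CO[Si](c1ccccc1)(c1ccccc1)C(C)(C)C | intermediate
19 | (2Z)-2-({[tert-butyl(diphenyl)silyl]oxy}methyl)but-2-enoic acid | C/C=C(/CO[Si](c1ccccc1)(c1ccccc1)C(C)(C)C)C(=O)O | intermediate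
20 | (2E,4S)-2-[(3E)-6-{[tert-butyl(dimethyl)silyl]oxy}-4-methylhex-3-en-1-yl]-4-hydroxyhepta-2,5,6-trien-1-yl (2Z)-2-({[tert-butyl(diphenyl)silyl]oxy}methyl)but-2-enoate | CC(C)(C)[Si](C)(C)OCC/C(C)=C/CC/C(COC(=O)/C(=C\C)CO[Si](c1ccccc1)(c1ccccc1)C(C)(C)C)=C\[C@@H](O)C=C=C | intermediate
21 | (2E,4S)-4-{[tert-butyl(dimethyl)silyl]oxy}-2-[(3E)-6-{[tert-butyl(dimethyl)silyl]oxy}-4-methylhex-3-en-1-yl]hepta-2,5,6-trien-1-yl (2Z)-2-({[tert-butyl(diphenyl)silyl]oxy}methyl)but-2-enoate | CC(C)(C)[Si](C)(C)OCC/C(C)=C/CC/C(COC(=O)/C(=C\C)CO[Si](c1ccccc1)(c1ccccc1)C(C)(C)C)=C\[C@@H](O[Si](C)(C)C(C)(C)C)C=C=C | intermediate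
22 | (2E,4S)-4-{[tert-butyl(dimethyl)silyl]oxy}-2-[(3E)-6-hydroxy-4-methylhex-3-en-1-yl]hepta-2,5,6-trien-1-yl (2Z)-2-({[tert-butyl(diphenyl)silyl]oxy}methyl)but-2-enoate | OCC/C(C)=C/CC/C(COC(=O)/C(=C\C)CO[Si](c1ccccc1)(c1ccccc1)C(C)(C)C)=C\[C@@H](O[Si](C)(C)C(C)(C)C)C=C=C | intermediate
23 | (2E,4S)-4-{[tert-butyl(dimethyl)silyl]oxy}-2-[(3E)-4-methyl-6-oxohex-3-en-1-yl]hepta-2,5,6-trien-1-yl (2Z)-2-({[tert-butyl(diphenyl)silyl]oxy}methyl)but-2-enoate | O=CC/C(C)=C/CC/C(COC(=O)/C(=C\C)CO[Si](c1ccccc1)(c1ccccc1)C(C)(C)C)=C\[C@@H](O[Si](C)(C)C(C)(C)C)C=C=C | intermediate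
24 | oxanickelacycle from 23, CO2 and nickel: five-membered ring Ni–C13H2–C11(=C7H–C6)–C12(=O)–O with C6 cis to the carboxylate; the two DBU ligands on nickel are not drawn | O=CC/C(C)=C/CC/C(COC(=O)/C(=C\C)CO[Si](c1ccccc1)(c1ccccc1)C(C)(C)C)=C\[C@@H](O[Si](C)(C)C(C)(C)C)/C=C2/C[Ni]OC2=O | intermediate
25 | γ-hydroxy acid: the seco acid of 26 (ten-membered ring closed, free C8 hydroxyl, C7 bearing the 1-carboxyvinyl group; configurations as in 26) | OC(=O)C(=C)[C@@H]1[C@@H](O)C/C(C)=C/CC/C(COC(=O)/C(=C\C)CO[Si](c2ccccc2)(c2ccccc2)C(C)(C)C)=C\[C@H]1O[Si](C)(C)C(C)(C)C | intermediate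
26 | the target with its C6 hydroxyl as tert-butyldimethylsilyl ether and its side-chain hydroxyl as tert-butyldiphenylsilyl ether | C=C1C(=O)O[C@H]2C/C(C)=C/CC/C(COC(=O)/C(=C\C)CO[Si](c3ccccc3)(c3ccccc3)C(C)(C)C)=C\[C@@H](O[Si](C)(C)C(C)(C)C)[C@H]12 | intermediate
27 | [(3aS,4R,5E,9E,11aS)-4-hydroxy-10-methyl-3-methylidene-2-oxo-2,3,3a,4,7,8,11,11a-octahydrocyclodeca[b]furan-6-yl]methyl (2Z)-2-(hydroxymethyl)but-2-enoate | C=C1C(=O)O[C@H]2C/C(C)=C/CC/C(COC(=O)/C(=C\C)CO)=C\[C@@H](O)[C@H]12 | target

**Count**

Total step count: 17. Longest linear sequence: 13 steps (steps 1–7 and 12–17, from compound 1).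

**Steps most likely to fail**

1. Step 16 (Proposed new method). What may go wrong:
 - allyl transfer between molecules before ring closure;
 - base-promoted migration of the β,γ-double bond of the aldehyde into conjugation;
 - insertion of zerovalent nickel into the allylic ester;
 - β-elimination of the silyloxy group from the allylnickel;
 - ring closure on the wrong face at C7 or C8.

2. Step 7. What may go wrong: further hydride reduction of the newly formed α-allenic alcohol, conjugate reduction of the enoate during the prolonged exposure that the SN2′ event needs, or loss of the primary silyl ether.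

 Fallback: it sets out from 11 and returns at 14. The same zinc–ProPhenol alkynylation with ethynyltrimethylsilane gives the silylalkynol ester F1. DIBAL-H (CH2Cl2, −78 °C) reduces only the ester to the diol F2. K2CO3 in MeOH frees the terminal alkyne F3. Crabbé homologation ((CH2O)n, CuI, dicyclohexylamine, dioxane, reflux) then turns the terminal alkyne into the terminal allene 14.

3. Step 6. What may go wrong: poor facial selectivity, or competing conjugate addition or methyl transfer on the doubly activated 4-oxo-enoate.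

 Fallback: it sets out from 11 and returns at 13. The lithium acetylide of 12 (n-BuLi, CeCl3, THF, −78 °C) adds without stereocontrol to give the racemic alcohol F4. Dess–Martin oxidation gives the ynone F5. Noyori asymmetric transfer hydrogenation (RuCl[(R,R)-TsDPEN](p-cymene), HCO2H/NEt3; antipode of the catalyst chosen to give the R-carbinol) returns 13.

Further compounds
F1 | step 7 | ethyl (2E,4R)-2-[(3E)-6-{[tert-butyl(dimethyl)silyl]oxy}-4-methylhex-3-en-1-yl]-4-hydroxy-6-(trimethylsilyl)hex-2-en-5-ynoate | CC(C)(C)[Si](C)(C)OCC/C(C)=C/CC/C(C(=O)OCC)=C\[C@@H](O)C#C[Si](C)(C)C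
F2 | step 7 | (2E,4R)-2-[(3E)-6-{[tert-butyl(dimethyl)silyl]oxy}-4-methylhex-3-en-1-yl]-6-(trimethylsilyl)hex-2-en-5-yne-1,4-diol | CC(C)(C)[Si](C)(C)OCC/C(C)=C/CC/C(CO)=C\[C@@H](O)C#C[Si](C)(C)C
F3 | step 7 | (2E,4R)-2-[(3E)-6-{[tert-butyl(dimethyl)silyl]oxy}-4-methylhex-3-en-1-yl]hex-2-en-5-yne-1,4-diol | CC(C)(C)[Si](C)(C)OCC/C(C)=C/CC/C(CO)=C\[C@@H](O)C#C
F4 | step 6 | racemic form of 13 (carbinol carbon unspecified) | CC(C)(C)[Si](C)(C)OCC/C(C)=C/CC/C(C(=O)OCC)=C\C(O)C#CCOC1CCCCO1
F5 | step 6 | ethyl (2E)-2-[(3E)-6-{[tert-butyl(dimethyl)silyl]oxy}-4-methylhex-3-en-1-yl]-7-(oxan-2-yloxy)-4-oxohept-2-en-5-ynoate | CC(C)(C)[Si](C)(C)OCC/C(C)=C/CC/C(C(=O)OCC)=C\C(=O)C#CCOC1CCCCO1
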